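**Strategy.** Ring B (C5–C10) is treated as a Diels–Alder cyclohexene: its C6/C7 trans-diol stands for a C6=C7 alkene, and C9–C10 is the all-cis fusion bond it shares with the C1–C10–C9–C11 cyclobutane. Cutting C5–C10 and C8–C9 gives an (E,E)-C5–C8 diene tethered through C4–C3–C2 to C1 of a 2-bromo-3-methylcyclobutenone. One intramolecular cycloaddition closes rings A and B and sets C5, C8, C9 and quaternary C10 from the single C1 centre; the bromine marks C9 for hydroxylation. Ring C then grows from C14 by Nozaki–Hiyama–Kishi coupling, hydroxyl-directed cyclopropanation and a carbene-catalysed C11–C12 acyloin closure.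

Key step: step 10

Conventions: abietane-type locants are used; α is the face of ring B that carries the C10 methyl (H-1, H-5, H-8, O-9 and O-11 are also α), β is the other face; "tricycle" means rings A and B plus the C1–C10–C9–C11 four-membered ring.

Assumption: intermediates with a free C14 hydroxyl (20–22, 32, 33) may sit partly as the five-membered C11 hemiketal; they are drawn and treated as the open hydroxy ketones through which they react.

Design notes:
- The cyclobutenone is built from the aldoketene and an ynol ether, then methyl addition with carbonyl transposition, because an aldoketene does not add usefully to an unactivated alkyne.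
- Bromine is placed on the vinylogous ester with NBS before the methyl group arrives, because elemental bromine on the finished dienyl cyclobutenone would attack the diene.
- The two chain ends are differentiated from the start (iodoalkene/boronate coupling), so no dienoate has to be reduced beside a second ester.
- The configurations of 18 and 19 were checked centre by centre against the target: (S)-C1 in 18 leads to the required C5, C8, C9 and C10, so neither structure needed correction.

**Route**

Step 1
Reactants: 1 isobutyraldehyde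
Product: 2 4-(2-methylprop-1-en-1-yl)morpholine
Conditions: morpholine, p-TsOH (cat.), toluene, reflux, Dean–Stark
Reagents that add atoms: morpholine C1COCCN1
Why: Acid-catalysed condensation of an α-branched aldehyde with a secondary amine under azeotropic water removal (enamine formation) gives the only possible enamine and creates no stereocentre.

Step 2
Reactants: 2 4-(2-methylprop-1-en-1-yl)morpholine; 3 methyl 4-chloro-4-oxobutanoate
Product: 5 methyl 5,5-dimethyl-4,6-dioxohexanoate, via iminium chloride 4 (not isolated)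
Conditions: MeCN, 0 → 60 °C; then H2O, rt
Reagents that add atoms: water O
Why: C-Acylation of the β,β-disubstituted enamine by the acid chloride (enamine acylation) gives an iminium salt with no α-hydrogen to lose, so hydrolysis delivers the non-enolisable C3-keto C5-aldehyde with the C4 gem-dimethyl group in place.

Step 3
Reactants: 5 methyl 5,5-dimethyl-4,6-dioxohexanoate
Product: 6 methyl (E)-7-iodo-5,5-dimethyl-4-oxohept-6-enoate
Conditions: CrCl2, CHI3, THF/1,4-dioxane, 0 °C → rt
Reagents that add atoms: iodoform IC(I)I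
Why: The Takai olefination is selective for the aldehyde over the ketone and ester and should give the (E)-iodoalkene, E selectivity being highest for α-quaternary aldehydes.

Step 4
Reactants: 6 methyl (E)-7-iodo-5,5-dimethyl-4-oxohept-6-enoate
Product: 7 methyl 3-{2-[(E)-4-iodo-2-methylbut-3-en-2-yl]-1,3-dioxolan-2-yl}propanoate
Conditions: TMSOCH2CH2OTMS, TMSOTf (cat.), CH2Cl2, −78 → −20 °C
Reagents that add atoms: 1,2-bis(trimethylsilyloxy)ethane C[Si](C)(C)OCCO[Si](C)(C)C
Why: Silyl-triflate-catalysed ketalisation with the bis-silyl ether of ethylene glycol is driven by formation of hexamethyldisiloxane and converts hindered ketones at low temperature without transesterifying the methyl ester.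

Step 5
Reactants: 7 methyl 3-{2-[(E)-4-iodo-2-methylbut-3-en-2-yl]-1,3-dioxolan-2-yl}propanoate; 8 (E)-tert-butyldimethyl{[3-(4,4,5,5-tetramethyl-1,3,2-dioxaborolan-2-yl)prop-2-en-1-yl]oxy}silane
Product: 10 3-{2-[(3E,5E)-7-(tert-butyldimethylsilyloxy)-2-methylhepta-3,5-dien-2-yl]-1,3-dioxolan-2-yl}propanoic acid, via methyl ester 9 (not isolated)
Conditions: Pd(PPh3)4 (cat.), LiOH (aq.), THF, 40 °C; then 0.5 M HCl to pH 4–5, 0 °C
Reagents that add atoms: lithium hydroxide [Li+].[OH-]
Why: Suzuki–Miyaura coupling of the two (E)-alkenyl partners proceeds with retention at both double bonds to give the (E,E)-diene, and the aqueous hydroxide that serves as its base then saponifies the methyl ester.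

Step 6
Reactants: 10 3-{2-[(3E,5E)-7-(tert-butyldimethylsilyloxy)-2-methylhepta-3,5-dien-2-yl]-1,3-dioxolan-2-yl}propanoic acid; 11 ethoxyacetylene
Product: 14 rac-3-ethoxy-4-({2-[(3E,5E)-7-(tert-butyldimethylsilyloxy)-2-methylhepta-3,5-dien-2-yl]-1,3-dioxolan-2-yl}methyl)cyclobut-2-en-1-one, via acid chloride 12 (not isolated), via ketene 13 (not isolated)
Conditions: 1-chloro-N,N,2-trimethylprop-1-en-1-amine, CH2Cl2, 0 °C; then slow addition to 11 (excess), Et3N, MeCN, 0 °C → rt
Reagents that add atoms: none
Why: The acid chloride is formed under neutral conditions and dehydrochlorinated to the aldoketene, which the electron-rich ynol ether traps in a regioselective ketene–alkyne [2+2] cycloaddition (carbonyl carbon to the CH terminus) faster than it dimerises or reaches the remote diene, so that C1 is created as a racemate.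

Step 7
Reactants: 14 rac-3-ethoxy-4-(side-chain-methyl)cyclobut-2-en-1-one
Product: 15 (R)-3-ethoxy-4-({2-[(3E,5E)-7-(tert-butyldimethylsilyloxy)-2-methylhepta-3,5-dien-2-yl]-1,3-dioxolan-2-yl}methyl)cyclobut-2-en-1-one
Conditions: preparative SFC, amylose tris(3,5-dimethylphenylcarbamate) phase, CO2/i-PrOH
Reagents that add atoms: none
Why: Chromatographic resolution on a polysaccharide phase separates the enantiomers, which are configurationally stable because enolisation at C1 would require a cyclobutadiene.

Step 8
Reactants: 15 (R)-3-ethoxycyclobutenone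
Product: 16 (R)-2-bromo-3-ethoxy-4-({2-[(3E,5E)-7-(tert-butyldimethylsilyloxy)-2-methylhepta-3,5-dien-2-yl]-1,3-dioxolan-2-yl}methyl)cyclobut-2-en-1-one
Conditions: NBS (1.05 equiv), CH2Cl2, −40 → 0 °C, dark
Reagents that add atoms: N-bromosuccinimide O=C1CCC(=O)N1Br
Why: The α-carbon of the vinylogous ester is by far the most nucleophilic site (electrophilic α-halogenation of a β-alkoxy enone), so one equivalent of NBS at low temperature should brominate the future C9 and leave the unactivated diene alone.

Step 9
Reactants: 16 (R)-2-bromo-3-ethoxycyclobutenone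
Product: 18 (S)-2-bromo-3-methyl-4-({2-[(3E,5E)-7-(tert-butyldimethylsilyloxy)-2-methylhepta-3,5-dien-2-yl]-1,3-dioxolan-2-yl}methyl)cyclobut-2-en-1-one, via tertiary carbinol 17 (not isolated)
Conditions: MeLi, THF, −78 °C; then 0.5 M HCl (aq.), 0 °C
Reagents that add atoms: methyllithium [Li]C; water O
Why: 1,2-Addition of methyllithium to the strained carbonyl and acid-induced ionisation of the carbinol to an ethoxy-stabilised cyclobutenyl cation that is hydrolysed (1,3-carbonyl transposition of a vinylogous ester) put the methyl group on C10 and the carbonyl on C11 without touching C1, whose descriptor changes from R to S only because the priorities of its two ring neighbours are exchanged.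

Step 10
Reactants: 18 (S)-2-bromo-3-methyl-4-(dienyl-dioxolanyl-methyl)cyclobut-2-en-1-one
Product: 19 tricyclic adduct: 9α-bromo-14-(tert-butyldimethylsilyloxy)-3,3-ethylenedioxy tricycle-6-en-11-one (1αH; 5αH; 8αH; 10α-CH3)
Conditions: ZnCl2 (1.0 M in Et2O, 1.2 equiv), CH2Cl2, −20 °C → rt
Reagents that add atoms: none
Why: ZnCl2 coordinates the C11 carbonyl and lowers the LUMO of the strained, bromine-activated C9=C10 bond, so that the tethered C5–C8 diene adds in a concerted but asynchronous [4+2] cycloaddition in which the C5–C10 bond is the more advanced; the closest known reaction type is the Lewis-acid-promoted Diels–Alder reaction of cyclobutenone and 2-bromocyclobutenone, tethered cases included. Ring A closes as the six-membered ring that contains the tether atoms C1–C4 between C10 and C5 (a fused, decatriene-type intramolecular closure), and ring B is the new cyclohexene formed by the two σ-bonds C5–C10 and C8–C9. C10 and C5 are set by the resident C1 centre, because the three-atom chain C2–C4 can bring the diene only to the cyclobutenone face that carries C2, which makes the A/cyclobutane junction cis and puts H-5 cis to the C10 methyl. C9 and C8 are set by the endo transition state: C11 and C1 are locked cis on the dienophile, so the carbonyl-endo arrangement is also the tether-endo one, and with C4 and C14 on the outside of the (E,E)-diene the B/cyclobutane junction becomes cis with H-8 cis to bromine. The step needs complete face and endo selectivity and enough reactivity at a tetrasubstituted alkene; the first two are enforced by the short tether and the ring-locked cis dienophile, the third is supplied by release of cyclobutene strain, the α-bromine, Lewis-acid activation and the gem-dimethyl/dioxolane conformational bias, while the low temperature suppresses electrocyclic opening to the vinylketene.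

Step 11
Reactants: 19 tricyclic adduct
Product: 20 9α-bromo-14-hydroxy tricycle-6-ene-3,11-dione
Conditions: 2 M HCl (aq.), THF, rt
Reagents that add atoms: water O
Why: Aqueous acid hydrolyses the dioxolane and the primary silyl ether in one operation (acetal hydrolysis and desilylation), the C3 ketone needing no further protection and the α-bromo ketone being stable to acid but not to base.

Step 12
Reactants: 20 9α-bromo-14-hydroxy tricycle-6-ene-3,11-dione
Product: 21 9α-bromo-6β,7β-epoxy-14-hydroxy tricycle-3,11-dione
Conditions: VO(acac)2 (cat.), t-BuOOH (decane), CH2Cl2, rt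
Reagents that add atoms: tert-butyl hydroperoxide CC(C)(C)OO
Why: In the vanadium-catalysed hydroxyl-directed epoxidation the peroxide is delivered from the homoallylic C14 oxygen, which is β at C8, so the oxirane forms on the β face, and the peracid-free oxidant cannot trigger Baeyer–Villiger oxidation of the cyclobutanone.

Step 13
Reactants: 21 6β,7β-epoxide
Product: 22 6α-acetoxy-9α-bromo-7β,14-dihydroxy tricycle-3,11-dione
Conditions: Ti(OiPr)4, AcOH, CH2Cl2, 0 °C → rt
Reagents that add atoms: acetic acid CC(=O)O
Why: Titanium bridging the C14 oxygen and the oxirane activates it for anti attack by acetate at the distal carbon C6, the position remote from the inductively withdrawing C8/C9 substituents (chelation-controlled opening of a 3,4-epoxy alcohol), which gives the 6α-acetate and the 7β-hydroxyl in one step.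

Step 14
Reactants: 22 6α-acetoxy-7β,14-diol
Product: 23 6α-acetoxy-9α-bromo-7β,14-bis(triethylsilyloxy) tricycle-3,11-dione
Conditions: TESOTf, 2,6-lutidine, CH2Cl2, −78 °C
Reagents that add atoms: triethylsilyl triflate CC[Si](CC)(CC)OS(=O)(=O)C(F)(F)F
Why: Silyl triflate with a hindered base silylates the primary and the secondary hydroxyl at low temperature (silyl ether formation) under conditions too mild and non-nucleophilic to enolise the ketones, shift the acetate or attack the α-bromo ketone.

Step 15
Reactants: 23 bis-silyl ether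
Product: 24 6α-acetoxy-7β,11,14-tris(triethylsilyloxy) tricycle-9(11)-en-3-one
Conditions: Zn dust, TESCl, TMEDA, THF, rt
Reagents that add atoms: chlorotriethylsilane CC[Si](CC)(CC)Cl
Why: Zinc inserts into the C9–Br bond of the α-bromo ketone and the zinc enolate is silylated on oxygen (regiospecific reductive enol silylation), which fixes the C9=C11 enol ether exactly where the bromine stood.

Step 16
Reactants: 24 C9=C11 silyl enol ether
Product: 26 6α-acetoxy-7β,9α,14-tris(triethylsilyloxy) tricycle-3,11-dione, via silyloxy epoxide 25 (not isolated)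
Conditions: DMDO (acetone), CH2Cl2, −78 → 0 °C; then rt
Reagents that add atoms: dimethyldioxirane CC1(C)OO1
Why: The neutral dioxirane epoxidises the electron-rich enol ether from the α face, the only face that keeps ring B cis-fused to the four-membered ring, and 1,4-silyl migration in the silyloxy oxirane (Rubottom oxidation) gives the 9α-silyloxy ketone without the Baeyer–Villiger risk of a peracid.

Step 17
Reactants: 26 tris-silyl ether
Product: 27 6α-acetoxy-3,11-dioxo-7β,9α-bis(triethylsilyloxy) tricycle-14-al
Conditions: (COCl)2, DMSO, CH2Cl2, −78 → −40 °C; Et3N, −78 °C → rt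
Reagents that add atoms: none
Why: Under Swern conditions a primary triethylsilyl ether is converted directly into the aldehyde (oxidative desilylation) while the secondary and tertiary silyl ethers and the acetate stay in place, and the mild base at low temperature should not epimerise C8.

Step 18
Reactants: 28 (E)-but-2-enal
Product: 29 (Z)-2-iodobut-2-enal
Conditions: I2, K2CO3, DMAP (cat.), THF/H2O, rt
Reagents that add atoms: iodine II
Why: Amine-catalysed conjugate addition, α-iodination and elimination (α-iodination of an enal) gives the preferred (Z)-isomer in which iodine is cis to the methyl group.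

Step 19
Reactants: 29 (Z)-2-iodobut-2-enal
Product: 30 (Z)-2-iodobut-2-en-1-ol
Conditions: NaBH4, CeCl3·7H2O, MeOH, 0 °C
Reagents that add atoms: none
Why: Luche reduction is a clean 1,2-reduction of the enal that leaves the alkenyl iodide and its geometry intact.

Step 20
Reactants: 30 (Z)-2-iodobut-2-en-1-ol
Product: 31 (Z)-triethyl[(2-iodobut-2-en-1-yl)oxy]silane
Conditions: TESCl, imidazole, CH2Cl2, 0 °C
Reagents that add atoms: chlorotriethylsilane CC[Si](CC)(CC)Cl
Why: Standard silylation of a primary alcohol installs the ether that a later Swern oxidation turns directly into the C12 aldehyde.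

Step 21
Reactants: 27 C14 aldehyde; 31 (Z)-triethyl[(2-iodobut-2-en-1-yl)oxy]silane
Product: 32 (14S)-14-hydroxy-14-[(Z)-1-(triethylsilyloxy)but-2-en-2-yl] derivative of 27 (C16 methyl cis to C14)
Conditions: CrCl2, NiCl2 (cat.), DMSO, rt
Reagents that add atoms: none
Why: The alkenylchromium reagent formed under nickel catalysis adds to the aldehyde only (Nozaki–Hiyama–Kishi coupling), with retention of the alkene geometry and tolerance of the ketones, acetate and silyl ethers, and Felkin–Anh attack anti to the quaternary C9 substituent of C8 is expected to favour the (14S)-carbinol.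

Step 22
Reactants: 32 (14S)-allylic alcohol
Product: 33 (14S)-carbinol carrying the (13S,16R)-2-methyl-1-[(triethylsilyloxy)methyl]cyclopropyl group (methyl cis to C14)
Conditions: Et2Zn, CH2I2, CH2Cl2, −10 → 0 °C
Reagents that add atoms: diiodomethane ICI
Why: In the hydroxyl-directed Simmons–Smith cyclopropanation the zinc carbenoid is delivered syn to the C14 oxygen in the conformer that minimises 1,3-allylic strain with the cis methyl group, which places C15 on the face required for C13 and C16, while the stereospecific addition keeps the methyl cis to C14.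

Step 23
Reactants: 33 cyclopropyl carbinol
Product: 34 keto aldehyde: C14 ketone bearing the (13S,16R)-1-formyl-2-methylcyclopropyl group
Conditions: (COCl)2, DMSO, CH2Cl2, −78 → −30 °C; Et3N, −78 → 0 °C
Reagents that add atoms: none
Why: One Swern operation oxidises the secondary cyclopropylcarbinol to the C14 ketone and converts the primary triethylsilyl ether into the C12 aldehyde, which cannot enolise because C13 is quaternary.

Step 24
Reactants: 34 keto aldehyde
Product: 35 tetracyclic α-ketol: 6α-acetoxy-11α-hydroxy-3,12,14-trioxo-7β,9α-bis(triethylsilyloxy) compound with the 13-spirocyclopropane (C15 α; C16 β; 16-methyl syn to C14)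
Conditions: 2-(pentafluorophenyl)-6,7-dihydro-5H-pyrrolo[2,1-c][1,2,4]triazol-2-ium tetrafluoroborate (20 mol%), DBU (20 mol%), THF, rt
Reagents that add atoms: none
Why: The carbene adds to the non-enolisable aldehyde and the resulting acyl-anion equivalent attacks the strained, highly electrophilic C11 ketone in an intramolecular crossed benzoin reaction that closes the six-membered ring C, the C8-anchored chain being able to reach C11 only from the β face so that the new hydroxyl is α and the junction cis.

Step 25
Reactants: 35 α-ketol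
Product: 36 12β-alcohol (6α-acetoxy-11α,12β-dihydroxy-3,14-dioxo-7β,9α-bis(triethylsilyloxy) tetracycle)
Conditions: Me4NBH(OAc)3, AcOH/MeCN, −30 °C
Reagents that add atoms: none
Why: The free C11 hydroxyl binds boron and delivers hydride to the α face of the neighbouring C12 ketone (hydroxyl-directed triacetoxyborohydride reduction), giving the 12β-alcohol trans to the C11 hydroxyl, while the C3 and C14 ketones have no free hydroxyl in reach and the reaction is stopped cold before the new C12 hydroxyl can direct a second reduction.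

Step 26
Reactants: 36 12β-alcohol
Product: 37 6α,12β-diacetate (11α-hydroxy-3,14-dioxo-7β,9α-bis(triethylsilyloxy) tetracycle)
Conditions: Ac2O, DMAP, pyridine, CH2Cl2, rt
Reagents that add atoms: acetic anhydride CC(=O)OC(C)=O
Why: DMAP-catalysed acetylation takes the only free secondary hydroxyl (C12) and leaves the hindered tertiary C11 hydroxyl untouched.

Step 27
Reactants: 37 bis-silyl diacetate
Product: 38 CNP0157858.3
Conditions: HF·pyridine, THF, 0 °C → rt
Reagents that add atoms: none
Why: Fluoride-mediated desilylation under buffered, non-basic conditions frees the C7 and C9 hydroxyls without migrating or cleaving the acetates or provoking retro-aldol or α-ketol chemistry.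

**Compound list**

1 | isobutyraldehyde | CC(C)C=O | starting material
2 | 4-(2-methylprop-1-en-1-yl)morpholine | CC(C)=CN1CCOCC1 | intermediate
3 | methyl 4-chloro-4-oxobutanoate | COC(=O)CCC(Cl)=O | starting material
4 | 4-(6-methoxy-2,2-dimethyl-3,6-dioxohexylidene)morpholin-4-ium chloride (not isolated) | COC(=O)CCC(=O)C(C)(C)C=[N+]1CCOCC1.[Cl-] | intermediate
5 | methyl 5,5-dimethyl-4,6-dioxohexanoate | COC(=O)CCC(=O)C(C)(C)C=O | intermediate
6 | methyl (E)-7-iodo-5,5-dimethyl-4-oxohept-6-enoate | COC(=O)CCC(=O)C(C)(C)/C=C/I | intermediate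
7 | methyl 3-{2-[(E)-4-iodo-2-methylbut-3-en-2-yl]-1,3-dioxolan-2-yl}propanoate | COC(=O)CCC1(OCCO1)C(C)(C)/C=C/I | intermediate
8 | (E)-tert-butyldimethyl{[3-(4,4,5,5-tetramethyl-1,3,2-dioxaborolan-2-yl)prop-2-en-1-yl]oxy}silane | CC(C)(C)[Si](C)(C)OC/C=C/B1OC(C)(C)C(C)(C)O1 | starting material
9 | methyl 3-{2-[(3E,5E)-7-(tert-butyldimethylsilyloxy)-2-methylhepta-3,5-dien-2-yl]-1,3-dioxolan-2-yl}propanoate (not isolated) | COC(=O)CCC1(OCCO1)C(C)(C)/C=C/C=C/CO[Si](C)(C)C(C)(C)C | intermediate
10 | 3-{2-[(3E,5E)-7-(tert-butyldimethylsilyloxy)-2-methylhepta-3,5-dien-2-yl]-1,3-dioxolan-2-yl}propanoic acid | OC(=O)CCC1(OCCO1)C(C)(C)/C=C/C=C/CO[Si](C)(C)C(C)(C)C | intermediate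
11 | ethoxyacetylene | CCOC#C | starting material
12 | acid chloride of 10 (not isolated) | ClC(=O)CCC1(OCCO1)C(C)(C)/C=C/C=C/CO[Si](C)(C)C(C)(C)C | intermediate
13 | ketene from 12: 3-{2-[(3E,5E)-7-(tert-butyldimethylsilyloxy)-2-methylhepta-3,5-dien-2-yl]-1,3-dioxolan-2-yl}prop-1-en-1-one (not isolated) | O=C=CCC1(OCCO1)C(C)(C)/C=C/C=C/CO[Si](C)(C)C(C)(C)C | intermediate
14 | rac-3-ethoxy-4-({2-[(3E,5E)-7-(tert-butyldimethylsilyloxy)-2-methylhepta-3,5-dien-2-yl]-1,3-dioxolan-2-yl}methyl)cyclobut-2-en-1-one | CCOC1=CC(=O)C1CC2(OCCO2)C(C)(C)/C=C/C=C/CO[Si](C)(C)C(C)(C)C | intermediate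
15 | (R)-enantiomer of 14 | CCOC1=CC(=O)[C@@H]1CC2(OCCO2)C(C)(C)/C=C/C=C/CO[Si](C)(C)C(C)(C)C | intermediate
16 | (R)-2-bromo-3-ethoxy-4-(side-chain-methyl)cyclobut-2-en-1-one (side chain as in 15) | CCOC1=C(Br)C(=O)[C@@H]1CC2(OCCO2)C(C)(C)/C=C/C=C/CO[Si](C)(C)C(C)(C)C | intermediate
17 | 2-bromo-3-ethoxy-1-methyl-4-(side-chain-methyl)cyclobut-2-en-1-ol, ring CH as in 16, carbinol centre as formed (not isolated) | CCOC1=C(Br)C(C)(O)[C@@H]1CC2(OCCO2)C(C)(C)/C=C/C=C/CO[Si](C)(C)C(C)(C)C | intermediate
18 | (S)-2-bromo-3-methyl-4-({2-[(3E,5E)-7-(tert-butyldimethylsilyloxy)-2-methylhepta-3,5-dien-2-yl]-1,3-dioxolan-2-yl}methyl)cyclobut-2-en-1-one | O=C1C(Br)=C(C)[C@@H]1CC2(OCCO2)C(C)(C)/C=C/C=C/CO[Si](C)(C)C(C)(C)C | intermediate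
19 | 9α-bromo-14-(tert-butyldimethylsilyloxy)-3,3-ethylenedioxy tricycle-6-en-11-one (1αH, 5αH, 8αH, 10α-CH3) | O=C1[C@]2(Br)[C@H](CO[Si](C)(C)C(C)(C)C)C=C[C@@H]3C(C)(C)C4(OCCO4)C[C@H]1[C@]23C | intermediate
20 | 9α-bromo-14-hydroxy tricycle-6-ene-3,11-dione | O=C1[C@]2(Br)[C@H](CO)C=C[C@@H]3C(C)(C)C(=O)C[C@H]1[C@]23C | intermediate
21 | 9α-bromo-6β,7β-epoxy-14-hydroxy tricycle-3,11-dione | O=C1[C@]2(Br)[C@H](CO)[C@@H]5O[C@@H]5[C@@H]3C(C)(C)C(=O)C[C@H]1[C@]23C | intermediate
22 | 6α-acetoxy-9α-bromo-7β,14-dihydroxy tricycle-3,11-dione | O=C1[C@]2(Br)[C@H](CO)[C@H](O)[C@@H](OC(C)=O)[C@@H]3C(C)(C)C(=O)C[C@H]1[C@]23C | intermediate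
23 | 6α-acetoxy-9α-bromo-7β,14-bis(triethylsilyloxy) tricycle-3,11-dione | O=C1[C@]2(Br)[C@H](CO[Si](CC)(CC)CC)[C@H](O[Si](CC)(CC)CC)[C@@H](OC(C)=O)[C@@H]3C(C)(C)C(=O)C[C@H]1[C@]23C | intermediate
24 | 6α-acetoxy-7β,11,14-tris(triethylsilyloxy) tricycle-9(11)-en-3-one | CC[Si](CC)(CC)OC1=C2[C@H](CO[Si](CC)(CC)CC)[C@H](O[Si](CC)(CC)CC)[C@@H](OC(C)=O)[C@@H]3C(C)(C)C(=O)C[C@H]1[C@]23C | intermediate
25 | 9α,11α-epoxide of 24 (not isolated) | CC[Si](CC)(CC)O[C@@]15O[C@]52[C@H](CO[Si](CC)(CC)CC)[C@H](O[Si](CC)(CC)CC)[C@@H](OC(C)=O)[C@@H]3C(C)(C)C(=O)C[C@H]1[C@]23C | intermediate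
26 | 6α-acetoxy-7β,9α,14-tris(triethylsilyloxy) tricycle-3,11-dione | O=C1[C@]2(O[Si](CC)(CC)CC)[C@H](CO[Si](CC)(CC)CC)[C@H](O[Si](CC)(CC)CC)[C@@H](OC(C)=O)[C@@H]3C(C)(C)C(=O)C[C@H]1[C@]23C | intermediate
27 | 6α-acetoxy-3,11-dioxo-7β,9α-bis(triethylsilyloxy) tricycle-14-al | O=C1[C@]2(O[Si](CC)(CC)CC)[C@H](C=O)[C@H](O[Si](CC)(CC)CC)[C@@H](OC(C)=O)[C@@H]3C(C)(C)C(=O)C[C@H]1[C@]23C | intermediate
28 | (E)-but-2-enal | C/C=C/C=O | starting material
29 | (Z)-2-iodobut-2-enal | C/C=C(\I)C=O | intermediate
30 | (Z)-2-iodobut-2-en-1-ol | C/C=C(\I)CO | intermediate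
31 | (Z)-triethyl[(2-iodobut-2-en-1-yl)oxy]silane | C/C=C(\I)CO[Si](CC)(CC)CC | intermediate
32 | (14S)-14-hydroxy-14-[(Z)-1-(triethylsilyloxy)but-2-en-2-yl] derivative of 27 | O=C1[C@]2(O[Si](CC)(CC)CC)[C@H]([C@H](O)/C(CO[Si](CC)(CC)CC)=C\C)[C@H](O[Si](CC)(CC)CC)[C@@H](OC(C)=O)[C@@H]3C(C)(C)C(=O)C[C@H]1[C@]23C | intermediate
33 | (14S)-carbinol with the (13S,16R)-2-methyl-1-[(triethylsilyloxy)methyl]cyclopropyl group | O=C1[C@]2(O[Si](CC)(CC)CC)[C@H]([C@H](O)[C@]5(C[C@H]5C)CO[Si](CC)(CC)CC)[C@H](O[Si](CC)(CC)CC)[C@@H](OC(C)=O)[C@@H]3C(C)(C)C(=O)C[C@H]1[C@]23C | intermediate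
34 | C14 ketone with the (13S,16R)-1-formyl-2-methylcyclopropyl group | O=C1[C@]2(O[Si](CC)(CC)CC)[C@H](C(=O)[C@]5(C[C@H]5C)C=O)[C@H](O[Si](CC)(CC)CC)[C@@H](OC(C)=O)[C@@H]3C(C)(C)C(=O)C[C@H]1[C@]23C | intermediate
35 | tetracyclic α-ketol: 6α-acetoxy-11α-hydroxy-3,12,14-trioxo-7β,9α-bis(triethylsilyloxy), 13-spirocyclopropane (C15 α, C16 β, methyl syn to C14) | CC(=O)O[C@@H]1[C@@H](O[Si](CC)(CC)CC)[C@H]2C(=O)[C@]3(C[C@H]3C)C(=O)[C@@]3(O)[C@H]4CC(=O)C(C)(C)[C@@H]1[C@@]4(C)[C@@]23O[Si](CC)(CC)CC | intermediate
36 | 12β-alcohol of 35 | CC(=O)O[C@@H]1[C@@H](O[Si](CC)(CC)CC)[C@H]2C(=O)[C@]3(C[C@H]3C)[C@@H](O)[C@@]3(O)[C@H]4CC(=O)C(C)(C)[C@@H]1[C@@]4(C)[C@@]23O[Si](CC)(CC)CC | intermediate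
37 | 6α,12β-diacetate, 7β,9α-bis(triethylsilyl) ether | CC(=O)O[C@@H]1[C@@H](O[Si](CC)(CC)CC)[C@H]2C(=O)[C@]3(C[C@H]3C)[C@@H](OC(C)=O)[C@@]3(O)[C@H]4CC(=O)C(C)(C)[C@@H]1[C@@]4(C)[C@@]23O[Si](CC)(CC)CC | intermediate
38 | CNP0157858.3 (6α,12β-diacetoxy-7β,9α,11α-trihydroxy-3,14-dioxo tetracycle, 13S,16R spirocyclopropane) | CC(=O)O[C@@H]1[C@@H](O)[C@H]2C(=O)[C@]3(C[C@H]3C)[C@@H](OC(C)=O)[C@@]3(O)[C@H]4CC(=O)C(C)(C)[C@@H]1[C@@]4(C)[C@@]23O | target

**Step count and risk**

Total step count: 27. Longest linear sequence: 24 steps (steps 1–17 and 21–27, from isobutyraldehyde); steps 18–20 prepare iodoalkene 31 from (E)-but-2-enal.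

The three steps most likely to fail:

1. Step 10. The tetrasubstituted C9=C10 bond may be too hindered to reach the transition state before the cyclobutenone opens to the vinylketene or the Lewis acid strips the dioxolane. The fallback replaces the neutral, Lewis-acid-complexed dienophile by a cationic one. It sets out from 18: silyl-transfer ketalisation of the cyclobutenone carbonyl (1,2-bis(trimethylsilyloxy)ethane, cat. TMSOTf, −78 °C) should give the C11 dioxolane of the bromocyclobutenone F1. Ionisation of this allylic ketal with TfOH at −78 °C generates the 1-alkoxy-2-bromocyclobutenyl (alkoxyallyl) cation, whose stepwise ionic [4+2] reaction with the tethered diene is a known way to force hindered cycloadditions at low temperature. It should give the bis-dioxolane cycloadduct F2. Aqueous HCl in THF (warming if needed) then removes both dioxolanes and the silyl ether, and the fallback comes back to the route at 20.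

2. Step 13 (together with the face selectivity of step 12). Acetate may open the oxirane at C7 instead of C6, or the directed oxidant may not reach the β face. The fallback delivers the C7 oxygen through a tether. It sets out from 20: DMDO should epoxidise the open α face to give the 6α,7α-epoxide F3. BF3·OEt2 in acetone then lets the C14 hydroxyl, as its acetone hemiketal, open the oxirane at C7 from the β face (six-membered closure, inversion) to the 7β,14-O-isopropylidene 6α-alcohol F4. Acetylation (Ac2O, DMAP, pyridine) gives its 6α-acetate F5, and aqueous acetic acid removes the acetonide, which comes back to the route at 22.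

3. Step 21. Facial selectivity at C14 may be low or reversed, and this would steer the cyclopropanation of step 22 to the wrong face. The fallback uses reagent control. It sets out from 32 as its C14 epimer mixture: Dess–Martin oxidation gives the C14 enone F6, and reduction with catecholborane and the enantiomer of 2-methyl-CBS-oxazaborolidine found suitable in a two-run screen should return the (14S)-carbinol (the catalyst treating the alkenyl group as the large substituent), coming back to the route at 32.

Further compounds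
F1 | step 10 | C11 ethylene ketal of 18 (S at the side-chain-bearing ring carbon) | CC1=C(Br)C2(OCCO2)[C@H]1CC3(OCCO3)C(C)(C)/C=C/C=C/CO[Si](C)(C)C(C)(C)C
F2 | step 10 | C11 ethylene ketal of 19 (bis-dioxolane cycloadduct) | C15(OCCO5)[C@]2(Br)[C@H](CO[Si](C)(C)C(C)(C)C)C=C[C@@H]3C(C)(C)C4(OCCO4)C[C@H]1[C@]23C
F3 | step 13 | 9α-bromo-6α,7α-epoxy-14-hydroxy tricycle-3,11-dione | O=C1[C@]2(Br)[C@H](CO)[C@H]5O[C@H]5[C@@H]3C(C)(C)C(=O)C[C@H]1[C@]23C
F4 | step 13 | 9α-bromo-6α-hydroxy-7β,14-O-isopropylidene tricycle-3,11-dione | O=C1[C@]2(Br)[C@@H]6COC(C)(C)O[C@@H]6[C@@H](O)[C@@H]3C(C)(C)C(=O)C[C@H]1[C@]23C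
F5 | step 13 | 6α-acetate of F4 | O=C1[C@]2(Br)[C@@H]6COC(C)(C)O[C@@H]6[C@@H](OC(C)=O)[C@@H]3C(C)(C)C(=O)C[C@H]1[C@]23C
F6 | step 21 | C14 enone: 14-oxo-14-[(Z)-1-(triethylsilyloxy)but-2-en-2-yl] derivative of 27 | O=C1[C@]2(O[Si](CC)(CC)CC)[C@H](C(=O)/C(CO[Si](CC)(CC)CC)=C\C)[C@H](O[Si](CC)(CC)CC)[C@@H](OC(C)=O)[C@@H]3C(C)(C)C(=O)C[C@H]1[C@]23C
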